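**Plan**

- Numbering and enabling feature: the chain runs from C1 (the CH2 carrying the angelate) to C15 (CMe2), and the lactone carbonyl on C11 is C20. O8 (acetate) and O12 (free hydroxyl) flank the trisubstituted C10=C11 alkene, which is exocyclic to the five-membered lactone (ring A: C11, C12, C13, O, C20) and carries C9 and C12 cis. A bridge O8–C(=O)–CH2–Si–O12 therefore holds that alkene cis inside a ten-membered ring (ring B), and its C(=O)–CH2 unit is the future acetate.
- Retrosynthesis, in order: Si–O12 and Si–CH2 (fluoride); C10=C11 (ring-closing metathesis); the open tether at Si–O12 and Si–CH2 (silylation, carbenoid Si–H insertion); then C8–C9 (allylation), C8–H (allylic oxidation) and the C1–O ester in the chain, and C11=CH2 and C14=C15 in the lactone.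
- Forward: nerol → neryl angelate → C8 enal → 8S homoallylic alcohol → diazoacetate. Separately, 2-deoxy-D-ribose → its 1,4-lactone (ring A) → isobutenyl lactone → α-methylene hydroxy lactone. The two fragments are joined through silicon, ring B is closed, and the bridge is cut to acetate plus hydroxyl.
- Stereochemistry: C12 and C13 are C3 and C4 of 2-deoxy-D-ribose, carried through unchanged. C8 is set by reagent-controlled Brown allylboration. 2Z comes from nerol, the angelate Z from angelic acid, 6E from the site selectivity of the SeO2 oxidation, and 10E from ring B.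

Key step: step 16

Remark: the target SMILES is read as 8S, 12S, 13R with 2Z, 6E, 10E and a (Z)-2-methylbut-2-enoate; ring A is trans-substituted, as in 2-deoxy-D-ribono-1,4-lactone.
Remark: silicon is brought in as HSiMe2Cl so that the Si–CH2 bond arises by carbenoid insertion; silylating a metal enolate of the allylic C8 ester is kept only as a fallback, because such enolates can rearrange [3,3].

**Route**

Step 1
Reactants: 1 nerol; 2 angelic acid
Product: 4 neryl angelate, via angelic 2,4,6-trichlorobenzoic anhydride 3 (not isolated)
Conditions: 2 (1.5 equiv), 2,4,6-trichlorobenzoyl chloride, Et3N, toluene, rt; then 1, 80 °C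
Reagents that add atoms: none
Why: Yamaguchi-type mixed-anhydride esterification run without a nucleophilic catalyst lets the primary allylic alcohol attack the less hindered angeloyl carbonyl, conditions under which angelates are known to form without drifting to the tiglate; no stereocentre is involved and both Z alkenes come in with the starting materials.

Step 2
Reactants: 4 neryl angelate
Product: 5 (2Z,6E)-8-hydroxyneryl angelate
Conditions: SeO2 (0.3 equiv), t-BuOOH (3 equiv), salicylic acid (0.1 equiv), CH2Cl2, rt
Reagents that add atoms: tert-butyl hydroperoxide, CC(C)(C)OO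
Why: Riley allylic oxidation (ene reaction, then [2,3]-sigmatropic shift, with SeO2 turned over by the hydroperoxide) should attack the (E)-methyl group of the most electron-rich trisubstituted alkene, because the C2=C3 alkene is deactivated by the allylic ester oxygen and the angelate alkene by conjugation, so C8 is oxygenated with the 6E geometry.

Step 3
Reactants: 5 (2Z,6E)-8-hydroxyneryl angelate
Product: 6 (2Z,6E)-8-oxoneryl angelate
Conditions: MnO2 (20 equiv), CH2Cl2, rt
Reagents that add atoms: none
Why: MnO2 oxidises only the allylic alcohol and should give the (E)-enal without touching esters or alkenes; any enal already formed in step 2 is this same compound and can be pooled.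

Step 4
Reactants: 6 (2Z,6E)-8-oxoneryl angelate
Product: 8 (2Z,6E,8S)-8-hydroxy-3,7-dimethylundeca-2,6,10-trien-1-yl angelate, via O8-diisopinocampheylborinate 7 (not isolated)
Conditions: (−)-Ipc2BOMe, allylMgBr, Et2O, −78 °C → rt; then 6, −78 °C; then NaBO3·4H2O, THF/H2O, rt
Reagents that add atoms: allylmagnesium bromide, C=CC[Mg]Br
Why: Brown allylboration with (−)-Ipc2B(allyl), made in the flask from the (+)-α-pinene-derived borinate, should deliver allyl through a closed chair transition state to the si face of the enal carbonyl and so set C8 as S under reagent control, while the esters are inert at −78 °C and the mild perborate work-up spares the angelate.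

Step 5
Reactants: 8 (2Z,6E,8S)-8-hydroxy-3,7-dimethylundeca-2,6,10-trien-1-yl angelate
Product: 9 C8 bromoacetate of 8
Conditions: BrCH2COBr, pyridine, CH2Cl2, 0 °C
Reagents that add atoms: bromoacetyl bromide, O=C(Br)CBr
Why: O-acylation of the secondary alcohol by the acid bromide with pyridine as acid scavenger is fast at 0 °C and leaves the C8–O bond, and hence the configuration, untouched.

Step 6
Reactants: 9 C8 bromoacetate of 8
Product: 10 C8 diazoacetate of 8
Conditions: TsNHNHTs, DBU, THF, 0 °C
Reagents that add atoms: N,N'-ditosylhydrazine, Cc1ccc(cc1)S(=O)(=O)NNS(=O)(=O)c1ccc(C)cc1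
Why: the established diazoacetate synthesis from bromoacetates (SN2 displacement of bromide by the sulfonylhydrazide anion, then two base-induced losses of sulfinate) runs at 0 °C, which should be mild enough for the angelate and the allylic esters.

Step 7
Reactants: 11 2-deoxy-D-ribose
Product: 12 2-deoxy-D-ribono-1,4-lactone
Conditions: Br2, H2O, rt
Reagents that add atoms: none
Why: bromine-water oxidation of the aldose at its hemiacetal carbon gives the aldonic acid, which settles as the five-membered 1,4-lactone (ring A), with C3 and C4 untouched.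

Step 8
Reactants: 12 2-deoxy-D-ribono-1,4-lactone
Product: 13 3,5-bis-O-TBS lactone
Conditions: TBSCl, imidazole, DMF, rt
Reagents that add atoms: tert-butyldimethylsilyl chloride, CC(C)(C)[Si](C)(C)Cl
Why: standard imidazole-promoted silylation protects both hydroxyls without affecting the lactone.

Step 9
Reactants: 13 3,5-bis-O-TBS lactone
Product: 14 3-O-TBS-5-hydroxy lactone
Conditions: TFA/H2O/THF (1:1:4), 0 °C
Reagents that add atoms: none
Why: acid-catalysed solvolysis removes the unhindered primary silyl ether much faster than the secondary one, a selectivity long used on bis-silylated deoxyribose derivatives.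

Step 10
Reactants: 14 3-O-TBS-5-hydroxy lactone
Product: 15 3-O-TBS lactone 5-aldehyde
Conditions: Dess–Martin periodinane, CH2Cl2, 0 °C → rt; used crude
Reagents that add atoms: none
Why: Dess–Martin oxidation is non-basic, so the α-acyloxy aldehyde should form without epimerisation of the neighbouring centre or β-elimination of the silyloxy group.

Step 11
Reactants: 15 3-O-TBS lactone 5-aldehyde
Product: 16 3-O-TBS-5-isobutenyl lactone
Conditions: iPrPPh3+ I−, n-BuLi, THF, 0 °C; then 15, −78 → 0 °C
Reagents that add atoms: isopropyltriphenylphosphonium iodide, CC(C)[P+](c1ccccc1)(c1ccccc1)c1ccccc1.[I-]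
Why: Wittig olefination, in which the unstabilised ylide adds to the aldehyde far faster than to the lactone carbonyl at −78 °C (as in known olefinations of lactone aldehydes), and since both ylide substituents are methyl no alkene geometry arises.

Step 12
Reactants: 16 3-O-TBS-5-isobutenyl lactone
Product: 17 α-(dimethylaminomethyl) lactone
Conditions: LiN(iPr)2, THF, −78 °C; then Me2N=CH2+ I−, −78 → 0 °C
Reagents that add atoms: N,N-dimethylmethyleneiminium iodide (Eschenmoser's salt), C=[N+](C)C.[I-]
Why: Mannich reaction of the lithium lactone enolate with the iminium salt, with attack anti to the neighbouring silyloxy group giving the 3S amine (a centre removed again in step 13), and at −78 °C silyloxide is too poor a leaving group for β-elimination to compete.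

Step 13
Reactants: 17 α-(dimethylaminomethyl) lactone
Product: 19 TBS-protected α-methylene lactone, via trimethylammonium iodide 18 (not isolated)
Conditions: MeI, MeOH, rt; then NaHCO3 (aq), CH2Cl2, rt
Reagents that add atoms: none
Why: quaternisation followed by base-induced E1cB (Hofmann-type) loss of trimethylamine should give the exo-methylene group, since trimethylammonium leaves far more readily than the β-silyloxy group.

Step 14
Reactants: 19 TBS-protected α-methylene lactone
Product: 20 α-methylene hydroxy lactone
Conditions: HF·pyridine, THF/pyridine, 0 °C → rt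
Reagents that add atoms: none
Why: desilylation with acidic fluoride should leave the Michael-acceptor lactone and the allylic C13–O bond alone, whereas basic fluoride could add to the acrylate.

Step 15
Reactants: 10 C8 diazoacetate of 8; 21 chlorodimethylsilane; 20 α-methylene hydroxy lactone
Product: 23 silylacetate-tethered diene, via C8 chlorodimethylsilylacetate 22 (not isolated)
Conditions: Rh2(OAc)4 (1 mol%), 21 (10 equiv), CH2Cl2, slow addition of 10, 0 °C → rt; evaporate; then 20, Et3N, CH2Cl2, 0 °C; Et3N-deactivated silica
Reagents that add atoms: none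
Why: dirhodium-carbenoid insertion into the Si–H bond of the hydrosilane (in large excess so that it outruns intramolecular cyclopropanation) followed by substitution of chloride at silicon by the lactone alcohol is a known one-pot route to α-(alkoxysilyl)acetates; no metal enolate of the allylic C8 ester is formed, so a [3,3] shift cannot intervene, and no stereocentre is touched.

Step 16
Reactants: 23 silylacetate-tethered diene
Product: 24 ten-membered cyclic silylacetate
Conditions: second-generation Hoveyda–Grubbs catalyst RuCl2(H2IMes)(=CH-C6H4-2-OiPr) (10 mol%), 2,6-dichloro-1,4-benzoquinone (20 mol%), toluene (0.001 M), 80 °C, argon sparge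
Reagents that add atoms: none
Why: The ruthenium alkylidene should form at the only monosubstituted alkene (the C10 vinyl group), add to the unsubstituted CH2 terminus of the lactone exo-methylene through a ruthenacyclobutane and cyclorevert with loss of ethene (Chauvin mechanism); the closest known reactions are silicon-tethered ring-closing metathesis and cross-metathesis of α-methylene-γ-butyrolactones with terminal alkenes. Ring B (C8, C9, C10, C11, C12, O, Si, CH2, C=O, O) closes by ring-closing metathesis, the new C10=C11 bond being endocyclic to it and exocyclic to ring A, and the long Si–O and Si–C bonds and the planar ester should ease medium-ring strain. No stereocentre is formed; the geometry is set by the ring, since a trisubstituted alkene in a ten-membered ring is strongly favoured to hold C9 and C12 cis, which is 10E (C9 anti to C20) and also the usual thermodynamic preference of α-alkylidene lactones. Site selectivity among six alkenes rests on substitution: the angelate, C2=C3, C6=C7 and C14=C15 alkenes are trisubstituted and do not initiate, and closure onto the isobutenyl group would need an eleven-membered ring and the expulsion of a disubstituted carbene. High dilution holds back dimerisation at the vinyl group, and the benzoquinone traps ruthenium hydrides that would move the exo-methylene into ring A.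

Step 17
Reactants: 24 ten-membered cyclic silylacetate
Product: 25 CNP0201198.1
Conditions: Bu4NF, AcOH (1:1, 3 equiv each), THF, 0 °C → rt
Reagents that add atoms: none
Why: fluoride attack at silicon should cleave the Si–O12 bond and expel the ester enolate of the α-silyl ester (protodesilylation), which acetic acid protonates at carbon to leave the C8 acetate, and the buffer keeps alkoxide and enolate concentrations low so that acyl migration, angelate isomerisation and conjugate addition should not occur.

**Compound list**

1 | nerol, (2Z)-3,7-dimethylocta-2,6-dien-1-ol | CC(C)=CCC/C(C)=C\CO | starting material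
2 | angelic acid, (2Z)-2-methylbut-2-enoic acid | C/C=C(/C)C(=O)O | starting material
3 | angelic 2,4,6-trichlorobenzoic anhydride | C/C=C(/C)C(=O)OC(=O)c1c(Cl)cc(Cl)cc1Cl | intermediate
4 | neryl angelate, (2Z)-3,7-dimethylocta-2,6-dien-1-yl (2Z)-2-methylbut-2-enoate | C/C=C(/C)C(=O)OC/C=C(/C)CCC=C(C)C | intermediate
5 | (2Z,6E)-8-hydroxy-3,7-dimethylocta-2,6-dien-1-yl (2Z)-2-methylbut-2-enoate | C/C=C(/C)C(=O)OC/C=C(/C)CC/C=C(\C)CO | intermediate
6 | (2Z,6E)-3,7-dimethyl-8-oxoocta-2,6-dien-1-yl (2Z)-2-methylbut-2-enoate | C/C=C(/C)C(=O)OC/C=C(/C)CC/C=C(\C)C=O | intermediate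
7 | O8-diisopinocampheylborinate of alcohol 8 (isopinocampheyl groups from (+)-α-pinene) | C/C=C(/C)C(=O)OC/C=C(/C)CC/C=C(\C)[C@H](CC=C)OB([C@@H]1C[C@@H]2C[C@H]([C@H]1C)C2(C)C)[C@@H]1C[C@@H]2C[C@H]([C@H]1C)C2(C)C | intermediate
8 | (2Z,6E,8S)-8-hydroxy-3,7-dimethylundeca-2,6,10-trien-1-yl (2Z)-2-methylbut-2-enoate | C/C=C(/C)C(=O)OC/C=C(/C)CC/C=C(\C)[C@H](CC=C)O | intermediate
9 | (2Z,6E,8S)-8-(2-bromoacetoxy)-3,7-dimethylundeca-2,6,10-trien-1-yl (2Z)-2-methylbut-2-enoate | C/C=C(/C)C(=O)OC/C=C(/C)CC/C=C(\C)[C@H](CC=C)OC(=O)CBr | intermediate
10 | (2Z,6E,8S)-8-(2-diazoacetoxy)-3,7-dimethylundeca-2,6,10-trien-1-yl (2Z)-2-methylbut-2-enoate | C/C=C(/C)C(=O)OC/C=C(/C)CC/C=C(\C)[C@H](CC=C)OC(=O)C=[N+]=[N-] | intermediate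
11 | 2-deoxy-D-ribose | O=CC[C@H](O)[C@H](O)CO | starting material
12 | 2-deoxy-D-ribono-1,4-lactone, (4S,5R)-4-hydroxy-5-(hydroxymethyl)dihydrofuran-2(3H)-one | O=C1C[C@H](O)[C@@H](CO)O1 | intermediate
13 | (4S,5R)-4-(tert-butyldimethylsilyloxy)-5-[(tert-butyldimethylsilyloxy)methyl]dihydrofuran-2(3H)-one | O=C1C[C@H](O[Si](C)(C)C(C)(C)C)[C@@H](CO[Si](C)(C)C(C)(C)C)O1 | intermediate
14 | (4S,5R)-4-(tert-butyldimethylsilyloxy)-5-(hydroxymethyl)dihydrofuran-2(3H)-one | O=C1C[C@H](O[Si](C)(C)C(C)(C)C)[C@@H](CO)O1 | intermediate
15 | (2S,3S)-3-(tert-butyldimethylsilyloxy)-5-oxotetrahydrofuran-2-carbaldehyde | O=C1C[C@H](O[Si](C)(C)C(C)(C)C)[C@@H](C=O)O1 | intermediate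
16 | (4S,5R)-4-(tert-butyldimethylsilyloxy)-5-(2-methylprop-1-en-1-yl)dihydrofuran-2(3H)-one | O=C1C[C@H](O[Si](C)(C)C(C)(C)C)[C@@H](C=C(C)C)O1 | intermediate
17 | (3S,4S,5R)-4-(tert-butyldimethylsilyloxy)-3-[(dimethylamino)methyl]-5-(2-methylprop-1-en-1-yl)dihydrofuran-2(3H)-one | O=C1[C@@H](CN(C)C)[C@H](O[Si](C)(C)C(C)(C)C)[C@@H](C=C(C)C)O1 | intermediate
18 | trimethylammonium iodide of 17 | O=C1[C@@H](C[N+](C)(C)C)[C@H](O[Si](C)(C)C(C)(C)C)[C@@H](C=C(C)C)O1.[I-] | intermediate
19 | (4S,5R)-4-(tert-butyldimethylsilyloxy)-3-methylene-5-(2-methylprop-1-en-1-yl)dihydrofuran-2(3H)-one | C=C1C(=O)O[C@H](C=C(C)C)[C@H]1O[Si](C)(C)C(C)(C)C | intermediate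
20 | (4S,5R)-4-hydroxy-3-methylene-5-(2-methylprop-1-en-1-yl)dihydrofuran-2(3H)-one | C=C1C(=O)O[C@H](C=C(C)C)[C@H]1O | intermediate
21 | chlorodimethylsilane | C[SiH](C)Cl | starting material
22 | C8 (chlorodimethylsilyl)acetate of alcohol 8 | C/C=C(/C)C(=O)OC/C=C(/C)CC/C=C(\C)[C@H](CC=C)OC(=O)C[Si](C)(C)Cl | intermediate
23 | silylacetate-tethered diene: C8 (dimethylsilyl)acetate of 8 bound through silicon to O12 of lactone 20 (8S, 12S, 13R) | C/C=C(/C)C(=O)OC/C=C(/C)CC/C=C(\C)[C@H](CC=C)OC(=O)C[Si](C)(C)O[C@@H]1[C@@H](C=C(C)C)OC(=O)C1=C | intermediate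
24 | ten-membered cyclic silylacetate (ring B) fused at C11 and C12 to the (10E)-alkylidene lactone (8S, 12S, 13R) | C/C=C(/C)C(=O)OC/C=C(/C)CC/C=C(\C)[C@@H]1C/C=C2/C(=O)O[C@H](C=C(C)C)[C@H]2O[Si](C)(C)CC(=O)O1 | intermediate
25 | CNP0201198.1, (2Z,6E,8S,10E)-8-acetoxy-10-[(4S,5R)-4-hydroxy-5-(2-methylprop-1-en-1-yl)-2-oxodihydrofuran-3(2H)-ylidene]-3,7-dimethyldeca-2,6-dien-1-yl (2Z)-2-methylbut-2-enoate | C/C=C(/C)C(=O)OC/C=C(/C)CC/C=C(\C)[C@H](C/C=C1/C(=O)O[C@H](C=C(C)C)[C@H]1O)OC(C)=O | target

**Step count and risks**

Total step count: 17. Longest linear sequence: 11 steps (2-deoxy-D-ribose 11 to target 25, steps 7 to 17); the nerol branch is 9 steps (steps 1 to 6, then 15 to 17).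

Steps most likely to fail:

1. Step 16. Intermolecular metathesis at the vinyl group (oligomers) may outpace closure of the medium ring, or ruthenium hydrides may move the exo-methylene into ring A. The fallback drops the tether. Alcohol 8 is acetylated (Ac2O, pyridine, DMAP, CH2Cl2) to (2Z,6E,8S)-8-acetoxy-3,7-dimethylundeca-2,6,10-trien-1-yl angelate F1. F1, used in excess, is then joined to hydroxy lactone 20 by cross-metathesis (second-generation Hoveyda–Grubbs catalyst RuCl2(H2IMes)(=CH-C6H4-2-OiPr), 2,6-dichloro-1,4-benzoquinone, CH2Cl2, 40 °C). This is a known reaction of α-methylene-γ-butyrolactones with terminal alkenes and is expected to favour the E-alkylidene lactone. The fallback sets out from 8 and 20 and comes back at target 25, bypassing 23 and 24; the geometry then rests on thermodynamic preference alone, and the hydroxyls are told apart by acetylating O8 before the fragments meet.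

2. Step 15. Cyclopropanation of the carbenoid onto the C6=C7 or vinyl alkene may compete with insertion into the electron-poor Si–H bond, or the chlorosilane may hydrolyse before it is silylated. The fallback sets out from bromoacetate 9. Zinc insertion (activated Zn, THF, 0 °C) gives the Reformatsky reagent F2, which is C-silylated with an excess of Me2SiCl2, the classical way to silylacetates, to give the same chlorosilylacetate 22. Excess dichlorosilane is evaporated, and 20 and Et3N are added to rejoin the route at 23. The mixture is kept at or below room temperature because the zinc enolate of an allylic ester can undergo a Reformatsky–Claisen shift on heating.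

3. Step 11. The basic ylide may epimerise the α-acyloxy aldehyde, trigger β-elimination of the silyloxy group or attack the lactone carbonyl. The fallback uses no basic reagent and sets out from aldehyde 15. Takai–Lombardo methylenation (Zn, CH2Br2, TiCl4, THF, 0 °C), which spares lactones and α-stereocentres, gives (4S,5R)-4-(tert-butyldimethylsilyloxy)-5-vinyldihydrofuran-2(3H)-one F3. Cross-metathesis of F3 with 2-methyl-2-butene (second-generation Grubbs catalyst RuCl2(H2IMes)(PCy3)(=CHPh), neat alkene/CH2Cl2, 40 °C), the usual way of turning a vinyl into an isobutenyl group, comes back to the route at 16.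

**Further compounds**

F1 | step 16 | (2Z,6E,8S)-8-acetoxy-3,7-dimethylundeca-2,6,10-trien-1-yl (2Z)-2-methylbut-2-enoate | C/C=C(/C)C(=O)OC/C=C(/C)CC/C=C(\C)[C@H](CC=C)OC(C)=O
F2 | step 15 | Reformatsky reagent (bromozinc enolate) of bromoacetate 9 | C/C=C(/C)C(=O)OC/C=C(/C)CC/C=C(\C)[C@H](CC=C)OC(=O)C[Zn]Br
F3 | step 11 | (4S,5R)-4-(tert-butyldimethylsilyloxy)-5-vinyldihydrofuran-2(3H)-one | O=C1C[C@H](O[Si](C)(C)C(C)(C)C)[C@@H](C=C)O1
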